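**Retrosynthetic overview**

1. Kazinol N (26) comes from its MOM ether 25, and 25 from aryl ketone 21 by a base-triggered para-quinone-methide deoxygenation of the benzylic C=O, which needs neither hydrogenation nor acid.
2. Ring A of 21 is cut across C1–C2 and C5–C6 into ynone 12 and diene 18 ([4+2] cycloaddition–aromatisation). The feature used is that ring A carries OMe on C2 (ortho) and OH on C4 (para) to C1, the carbon bearing the three-carbon chain; a 1,1-dimethoxy-3-silyloxybutadiene lays down exactly this pattern around the acyl-bearing carbon of an ynone, so the two oxygens are differentiated as they are built.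
3. Ynone 12 comes from chromene-6-carbaldehyde 8 (two-carbon olefination, CuH conjugate reduction, Weinreb amide, ethynyl Grignard); the formyl carbon becomes the benzylic CH2 on ring B.
4. Aldehyde 8 comes from bromocatechol aldehyde 1: propargylation of O4, MOM on O5, propargyl Claisen/electrocyclisation to the pyran ring, Stille prenylation at C–Br.
5. Ring order: benzene ring B is bought, the pyran ring of the chromene is closed first (step 3), ring A last (step 12).

Key step: step 12

Assumptions: compounds 1, 2, 13, 14 and all un-numbered reagents are taken as commercial. Ar stands for the ring B unit 8-(methoxymethoxy)-2,2-dimethyl-5-(3-methylbut-2-en-1-yl)-2H-chromen-6-yl. Compounds 22 and 23 are racemic; their single stereocentre is erased in step 15, and the target is achiral.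

**Route**

Step 1
Reactants: 1 2-bromo-4,5-dihydroxybenzaldehyde; 2 3-chloro-3-methylbut-1-yne
Product: 3 2-bromo-5-hydroxy-4-[(2-methylbut-3-yn-2-yl)oxy]benzaldehyde
Conditions: DBU (1.05 equiv), CuCl2·2H2O (cat.), MeCN, 0 °C, N2
Reagents that add atoms: none
Why: The hydroxyl para to the formyl group is the more acidic one and is the only one ionised by one equivalent of base, so the copper-catalysed O-propargylation of a phenol with a tertiary propargylic chloride should take place at O4.

Step 2
Reactants: 3 2-bromo-5-hydroxy-4-[(2-methylbut-3-yn-2-yl)oxy]benzaldehyde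
Product: 4 2-bromo-5-(methoxymethoxy)-4-[(2-methylbut-3-yn-2-yl)oxy]benzaldehyde
Conditions: MOMCl, i-Pr2NEt, CH2Cl2, 0 °C → rt
Reagents that add atoms: chloromethyl methyl ether, COCCl
Why: Standard O-alkylation of the remaining phenol gives a methoxymethyl ether that is stable to heat, organometallic reagents, hydride and base in all later steps.

Step 3
Reactants: 4 2-bromo-5-(methoxymethoxy)-4-[(2-methylbut-3-yn-2-yl)oxy]benzaldehyde
Product: 7 5-bromo-8-(methoxymethoxy)-2,2-dimethyl-2H-chromene-6-carbaldehyde, via allenylphenol 5 (not isolated), via ortho-quinone methide 6 (not isolated)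
Conditions: N,N-diethylaniline, 180 °C
Reagents that add atoms: none
Why: The aromatic propargyl Claisen rearrangement can only go to C3, the one free ortho carbon, and the allenylphenol then undergoes a 1,5-hydrogen shift and 6π oxa-electrocyclisation that close the 2,2-dimethylpyran ring.

Step 4
Reactants: 7 5-bromo-8-(methoxymethoxy)-2,2-dimethyl-2H-chromene-6-carbaldehyde
Product: 8 8-(methoxymethoxy)-2,2-dimethyl-5-(3-methylbut-2-en-1-yl)-2H-chromene-6-carbaldehyde
Conditions: Bu3SnCH2CH=CMe2, Pd(PPh3)4 (cat.), DMF, 100 °C
Reagents that add atoms: tributyl(3-methylbut-2-en-1-yl)stannane, CCCC[Sn](CCCC)(CCCC)CC=C(C)C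
Why: Stille coupling of the aryl bromide, activated by the ortho formyl group, proceeds through an aryl(prenyl)palladium species that should reductively eliminate at the less substituted allyl terminus, the di-ortho-substituted aryl group favouring the linear prenyl product.

Step 5
Reactants: 8 8-(methoxymethoxy)-2,2-dimethyl-5-(3-methylbut-2-en-1-yl)-2H-chromene-6-carbaldehyde
Product: 9 ethyl (2E)-3-Ar-prop-2-enoate
Conditions: (EtO)2P(O)CH2CO2Et, NaH, THF, 0 °C → rt
Reagents that add atoms: triethyl phosphonoacetate, CCOC(=O)CP(=O)(OCC)OCC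
Why: Horner–Wadsworth–Emmons olefination of an aromatic aldehyde with a stabilised phosphonate anion should give the E-enoate, whose geometry is of no consequence because the alkene is reduced next.

Step 6
Reactants: 9 ethyl (2E)-3-Ar-prop-2-enoate
Product: 10 ethyl 3-Ar-propanoate
Conditions: [(Ph3P)CuH]6 (cat.), (EtO)2MeSiH, t-BuOH, toluene, rt
Reagents that add atoms: none
Why: Conjugate reduction by catalytic (Ph3P)CuH hydrocuprates only the polarised enoate, leaving the prenyl and chromene alkenes alone, and it forms no radical anion that could cyclise onto the ortho prenyl group.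

Step 7
Reactants: 10 ethyl 3-Ar-propanoate
Product: 11 N-methoxy-N-methyl-3-Ar-propanamide
Conditions: MeNH(OMe)·HCl, i-PrMgCl, THF, −20 → 0 °C
Reagents that add atoms: N,O-dimethylhydroxylamine hydrochloride, CNOC.Cl
Why: Aminolysis of an ester by ClMgN(OMe)Me, formed in the flask from the amine salt and i-PrMgCl, is a standard Weinreb amide synthesis and touches neither the acetal nor the alkenes.

Step 8
Reactants: 11 N-methoxy-N-methyl-3-Ar-propanamide
Product: 12 5-Ar-pent-1-yn-3-one
Conditions: HC≡CMgBr, THF, 0 °C; quench into cold 1 M aq. HCl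
Reagents that add atoms: ethynylmagnesium bromide, C#C[Mg]Br
Why: In this Weinreb ketone synthesis the chelated tetrahedral magnesium adduct prevents over-addition, and the cold acid quench protonates the released amine so that it cannot add to the terminal ynone.

Step 9
Reactants: 13 acetyl chloride; 14 1,1-dichloroethene
Product: 16 4,4-dichlorobut-3-en-2-one, via 4,4,4-trichlorobutan-2-one 15 (not isolated)
Conditions: AlCl3, CH2Cl2, 0 °C → rt; ice-water work-up; distillation (loss of HCl)
Reagents that add atoms: none
Why: Friedel–Crafts-type acylation of the alkene at its CH2 terminus gives the chlorine-stabilised cation, which captures chloride, and the β-chloro ketone then loses HCl by β-elimination on heating.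

Step 10
Reactants: 16 4,4-dichlorobut-3-en-2-one
Product: 17 4,4-dimethoxybut-3-en-2-one
Conditions: NaOMe (2 equiv), MeOH, 0 °C → rt
Reagents that add atoms: sodium methoxide, [Na+].[O-]C
Why: Two successive conjugate addition–elimination steps of methoxide at the β-carbon of the β,β-dichloroenone give the acyl ketene acetal.

Step 11
Reactants: 17 4,4-dimethoxybut-3-en-2-one
Product: 18 1,1-dimethoxy-3-(trimethylsilyloxy)buta-1,3-diene
Conditions: Me3SiCl, Et3N, ZnCl2 (cat.), toluene, 40 °C; filtration and distillation under exclusion of moisture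
Reagents that add atoms: chlorotrimethylsilane, C[Si](C)(C)Cl
Why: Soft enolisation of the methyl ketone and O-silylation is the usual preparation of 2-silyloxybutadienes, and the methyl group is the only enolisable position.

Step 12
Reactants: 12 5-Ar-pent-1-yn-3-one; 18 1,1-dimethoxy-3-(trimethylsilyloxy)buta-1,3-diene
Product: 21 1-(4-hydroxy-2-methoxyphenyl)-3-Ar-propan-1-one, via cyclohexadiene cycloadduct 19 (not isolated), via aryl trimethylsilyl ether 20 (not isolated)
Conditions: 18 (excess), toluene, 0 °C → rt (50 °C if slow); then K2CO3 (cat.), MeOH, rt; aq. NH4Cl work-up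
Reagents that add atoms: none
Why: The CH2 terminus of diene 18 carries the largest HOMO coefficient because the 1,1-dimethoxy and 3-silyloxy donors reinforce each other, so it bonds to the β-carbon of the terminal ynone while the ketene acetal carbon bonds to the α-carbon, in a concerted but strongly asynchronous [4+2] cycloaddition (a stepwise Michael addition–ring closure would lead to the same adduct). The closest known reaction is the cycloaddition–aromatisation of 1,1-dialkoxy-3-silyloxybutadienes with acetylenic ketones and esters, which gives 4-hydroxy-2-alkoxyaryl carbonyl compounds. Ring A is closed as a six-membered carbocycle by intermolecular [4+2] annulation forming C1–C2 and C5–C6; cyclohexa-1,4-diene 19 then aromatises by 1,4-elimination of methanol from the ketal carbon, and methanolysis of aryl silyl ether 20 frees the phenol. No stereocentre is formed. The selectivity required is regiochemical (methoxy ortho and hydroxyl para to the acyl carbon), and the polarity match of diene and ynone secures it. Chemoselectivity follows because the ynone is the only electron-poor π bond, and the reaction needs no Lewis acid, so the MOM ether and the chromene and prenyl alkenes should be untouched.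

Step 13
Reactants: 21 1-(4-hydroxy-2-methoxyphenyl)-3-Ar-propan-1-one
Product: 22 4-(1-hydroxy-3-Ar-propyl)-3-methoxyphenol (racemic)
Conditions: NaBH4 (excess), MeOH/THF, 0 °C → rt; neutral work-up, crude product used directly
Reagents that add atoms: none
Why: Borohydride reduction of the aryl ketone, as is routine for para-hydroxyacetophenones, gives the benzylic alcohol as a racemate whose stereocentre is removed in step 15.

Step 14
Reactants: 22 4-(1-hydroxy-3-Ar-propyl)-3-methoxyphenol (racemic)
Product: 23 1-(4-acetoxy-2-methoxyphenyl)-3-Ar-propyl acetate (racemic)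
Conditions: Ac2O, pyridine, DMAP (cat.), CH2Cl2, 0 °C → rt
Reagents that add atoms: acetic anhydride, CC(=O)OC(C)=O
Why: Nucleophile-catalysed acetylation of both hydroxyls gives the benzylic position a leaving group and the phenol a base-labile mask, without any acid that could ionise the electron-rich benzylic centre.

Step 15
Reactants: 23 1-(4-acetoxy-2-methoxyphenyl)-3-Ar-propyl acetate (racemic)
Product: 25 3-methoxy-4-(3-Ar-propyl)phenol, via para-quinone methide 24 (not isolated)
Conditions: NaBH4 (excess), EtOH/THF, 0 °C → rt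
Reagents that add atoms: none
Why: This is the known borohydride reduction of para-acetoxybenzyl acetates: ethanolysis of the phenolic acetate gives the phenoxide, 1,6-elimination of the benzylic acetate gives the para-quinone methide, and 1,6-addition of hydride gives the methylene, all in basic medium in which ring B and the prenyl alkene are not nucleophilic enough to trap the intermediate.

Step 16
Reactants: 25 3-methoxy-4-(3-Ar-propyl)phenol
Product: 26 Kazinol N
Conditions: 3 M aq. HCl, MeOH, 40 °C
Reagents that add atoms: none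
Why: Acid-catalysed acetal cleavage removes the MOM group under dilute conditions that 2,2-dimethylchromenes and prenyl groups tolerate, and no phenol sits ortho to the prenyl group to cyclise onto it.

**Compound list**

1 | 2-bromo-4,5-dihydroxybenzaldehyde | O=Cc1cc(O)c(O)cc1Br | starting material
2 | 3-chloro-3-methylbut-1-yne | CC(C)(Cl)C#C | starting material
3 | 2-bromo-5-hydroxy-4-[(2-methylbut-3-yn-2-yl)oxy]benzaldehyde | O=Cc1cc(O)c(OC(C)(C)C#C)cc1Br | intermediate
4 | 2-bromo-5-(methoxymethoxy)-4-[(2-methylbut-3-yn-2-yl)oxy]benzaldehyde | O=Cc1cc(OCOC)c(OC(C)(C)C#C)cc1Br | intermediate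
5 | 2-bromo-4-hydroxy-5-(methoxymethoxy)-3-(3-methylbuta-1,2-dien-1-yl)benzaldehyde (allenylphenol) | O=Cc1cc(OCOC)c(O)c(C=C=C(C)C)c1Br | intermediate (not isolated)
6 | 2-bromo-5-(methoxymethoxy)-3-(3-methylbut-2-en-1-ylidene)-4-oxocyclohexa-1,5-diene-1-carbaldehyde (ortho-quinone methide) | O=CC1=C(Br)C(=CC=C(C)C)C(=O)C(OCOC)=C1 | intermediate (not isolated)
7 | 5-bromo-8-(methoxymethoxy)-2,2-dimethyl-2H-chromene-6-carbaldehyde | O=Cc1cc(OCOC)c2OC(C)(C)C=Cc2c1Br | intermediate
8 | 8-(methoxymethoxy)-2,2-dimethyl-5-(3-methylbut-2-en-1-yl)-2H-chromene-6-carbaldehyde | O=Cc1cc(OCOC)c2OC(C)(C)C=Cc2c1CC=C(C)C | intermediate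
9 | ethyl (2E)-3-[8-(methoxymethoxy)-2,2-dimethyl-5-(3-methylbut-2-en-1-yl)-2H-chromen-6-yl]prop-2-enoate | CCOC(=O)/C=C/c1cc(OCOC)c2OC(C)(C)C=Cc2c1CC=C(C)C | intermediate
10 | ethyl 3-[8-(methoxymethoxy)-2,2-dimethyl-5-(3-methylbut-2-en-1-yl)-2H-chromen-6-yl]propanoate | CCOC(=O)CCc1cc(OCOC)c2OC(C)(C)C=Cc2c1CC=C(C)C | intermediate
11 | N-methoxy-N-methyl-3-[8-(methoxymethoxy)-2,2-dimethyl-5-(3-methylbut-2-en-1-yl)-2H-chromen-6-yl]propanamide | CON(C)C(=O)CCc1cc(OCOC)c2OC(C)(C)C=Cc2c1CC=C(C)C | intermediate
12 | 5-[8-(methoxymethoxy)-2,2-dimethyl-5-(3-methylbut-2-en-1-yl)-2H-chromen-6-yl]pent-1-yn-3-one | C#CC(=O)CCc1cc(OCOC)c2OC(C)(C)C=Cc2c1CC=C(C)C | intermediate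
13 | acetyl chloride | CC(Cl)=O | starting material
14 | 1,1-dichloroethene | C=C(Cl)Cl | starting material
15 | 4,4,4-trichlorobutan-2-one | CC(=O)CC(Cl)(Cl)Cl | intermediate (not isolated)
16 | 4,4-dichlorobut-3-en-2-one | CC(=O)C=C(Cl)Cl | intermediate
17 | 4,4-dimethoxybut-3-en-2-one | COC(OC)=CC(C)=O | intermediate
18 | 1,1-dimethoxy-3-(trimethylsilyloxy)buta-1,3-diene | COC(OC)=CC(=C)O[Si](C)(C)C | intermediate
19 | 1-[6,6-dimethoxy-4-(trimethylsilyloxy)cyclohexa-1,4-dien-1-yl]-3-[8-(methoxymethoxy)-2,2-dimethyl-5-(3-methylbut-2-en-1-yl)-2H-chromen-6-yl]propan-1-one | COC1(OC)C=C(O[Si](C)(C)C)CC=C1C(=O)CCc1cc(OCOC)c2OC(C)(C)C=Cc2c1CC=C(C)C | intermediate (not isolated)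
20 | 1-[2-methoxy-4-(trimethylsilyloxy)phenyl]-3-[8-(methoxymethoxy)-2,2-dimethyl-5-(3-methylbut-2-en-1-yl)-2H-chromen-6-yl]propan-1-one | COc1cc(O[Si](C)(C)C)ccc1C(=O)CCc1cc(OCOC)c2OC(C)(C)C=Cc2c1CC=C(C)C | intermediate (not isolated)
21 | 1-(4-hydroxy-2-methoxyphenyl)-3-[8-(methoxymethoxy)-2,2-dimethyl-5-(3-methylbut-2-en-1-yl)-2H-chromen-6-yl]propan-1-one | COc1cc(O)ccc1C(=O)CCc1cc(OCOC)c2OC(C)(C)C=Cc2c1CC=C(C)C | intermediate
22 | 4-{1-hydroxy-3-[8-(methoxymethoxy)-2,2-dimethyl-5-(3-methylbut-2-en-1-yl)-2H-chromen-6-yl]propyl}-3-methoxyphenol, racemic | COc1cc(O)ccc1C(O)CCc1cc(OCOC)c2OC(C)(C)C=Cc2c1CC=C(C)C | intermediate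
23 | 1-(4-acetoxy-2-methoxyphenyl)-3-[8-(methoxymethoxy)-2,2-dimethyl-5-(3-methylbut-2-en-1-yl)-2H-chromen-6-yl]propyl acetate, racemic | COc1cc(OC(C)=O)ccc1C(OC(C)=O)CCc1cc(OCOC)c2OC(C)(C)C=Cc2c1CC=C(C)C | intermediate
24 | 3-methoxy-4-{3-[8-(methoxymethoxy)-2,2-dimethyl-5-(3-methylbut-2-en-1-yl)-2H-chromen-6-yl]propylidene}cyclohexa-2,5-dien-1-one (para-quinone methide) | COC1=CC(=O)C=CC1=CCCc1cc(OCOC)c2OC(C)(C)C=Cc2c1CC=C(C)C | intermediate (not isolated)
25 | 3-methoxy-4-{3-[8-(methoxymethoxy)-2,2-dimethyl-5-(3-methylbut-2-en-1-yl)-2H-chromen-6-yl]propyl}phenol | COc1cc(O)ccc1CCCc1cc(OCOC)c2OC(C)(C)C=Cc2c1CC=C(C)C | intermediate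
26 | Kazinol N, 6-[3-(4-hydroxy-2-methoxyphenyl)propyl]-2,2-dimethyl-5-(3-methylbut-2-en-1-yl)-2H-chromen-8-ol (achiral) | COc1cc(O)ccc1CCCc1cc(O)c2c(c1CC=C(C)C)C=CC(C)(C)O2 | target

**Step count**

Total: 16 steps. Longest linear sequence: 13 steps (steps 1–8 and 12–16); the diene branch (steps 9–11) joins at step 12.

**Steps most likely to fail, with fallbacks**

Step 12 (ring A annulation). The diene may add only once and give an open-chain Michael adduct that hydrolyses instead of closing. The diene may also be protodesilylated, or the terminal ynone may oligomerise, before cycloaddition is complete. The fallback brings ring A in ready-made. It sets out from Weinreb amide 11 and returns at 21. Commercial 4-bromo-3-methoxyphenol F1 would be silylated with t-BuMe2SiCl and imidazole in DMF to give (4-bromo-3-methoxyphenoxy)(tert-butyl)dimethylsilane F2, and bromine–lithium exchange of F2 with n-BuLi in THF at −78 °C would give [4-(tert-butyldimethylsilyloxy)-2-methoxyphenyl]lithium F3 in solution. Addition of F3 to 11 at −78 °C, followed by an aqueous NH4Cl quench, would give 1-[4-(tert-butyldimethylsilyloxy)-2-methoxyphenyl]-3-[8-(methoxymethoxy)-2,2-dimethyl-5-(3-methylbut-2-en-1-yl)-2H-chromen-6-yl]propan-1-one F4 as the silyl-protected ketone. Treatment of F4 with Bu4NF in THF at 0 °C and an aqueous NH4Cl work-up would then release ketone 21.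

Step 4 (prenylation). The prenyl group may be transferred through its tertiary carbon to give the 1,1-dimethylallyl isomer, or the hindered bromide flanked by two ortho substituents may undergo protodebromination instead of coupling. The fallback sets out from bromide 7 and returns at 8. Suzuki–Miyaura coupling of 7 with allylboronic acid pinacol ester (Pd(PPh3)4, CsF, THF, reflux), in which the symmetrical allyl group leaves no regiochemical question, would give 8-(methoxymethoxy)-2,2-dimethyl-5-(prop-2-en-1-yl)-2H-chromene-6-carbaldehyde F5 as the allyl arene. Cross-metathesis of F5 with an excess of 2-methylbut-2-ene (second-generation Grubbs catalyst, CH2Cl2, 40 °C) would then give 8; the hindered cyclic chromene alkene should not take part.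

Step 15 (quinone methide reduction). The para-quinone methide may be captured by ethoxide or may tautomerise to the 4-vinylphenol faster than hydride adds. The electron-rich benzylic acetate may also ionise and decompose during handling. The fallback removes the carbonyl oxygen without any benzylic leaving group. It sets out from ketone 21 and returns at 25. Condensation of 21 with 4-methylbenzenesulfonohydrazide (EtOH, cat. AcOH, 60 °C) would give the tosylhydrazone 4-methyl-N'-{1-(4-hydroxy-2-methoxyphenyl)-3-[8-(methoxymethoxy)-2,2-dimethyl-5-(3-methylbut-2-en-1-yl)-2H-chromen-6-yl]propylidene}benzenesulfonohydrazide F6 as the only new intermediate. Reduction of F6 with an excess of catecholborane (CHCl3, 0 °C), then NaOAc·3H2O at reflux, would give 25 with loss of dinitrogen and sulfinate; the alkenes are not hydroborated at this temperature.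

**Further compounds**

F1 | step 12 | 4-bromo-3-methoxyphenol | COc1cc(O)ccc1Br
F2 | step 12 | (4-bromo-3-methoxyphenoxy)(tert-butyl)dimethylsilane | COc1cc(O[Si](C)(C)C(C)(C)C)ccc1Br
F3 | step 12 | [4-(tert-butyldimethylsilyloxy)-2-methoxyphenyl]lithium | [Li]c1ccc(O[Si](C)(C)C(C)(C)C)cc1OC
F4 | step 12 | 1-[4-(tert-butyldimethylsilyloxy)-2-methoxyphenyl]-3-[8-(methoxymethoxy)-2,2-dimethyl-5-(3-methylbut-2-en-1-yl)-2H-chromen-6-yl]propan-1-one | COc1cc(O[Si](C)(C)C(C)(C)C)ccc1C(=O)CCc1cc(OCOC)c2OC(C)(C)C=Cc2c1CC=C(C)C
F5 | step 4 | 8-(methoxymethoxy)-2,2-dimethyl-5-(prop-2-en-1-yl)-2H-chromene-6-carbaldehyde | O=Cc1cc(OCOC)c2OC(C)(C)C=Cc2c1CC=C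
F6 | step 15 | 4-methyl-N'-{1-(4-hydroxy-2-methoxyphenyl)-3-[8-(methoxymethoxy)-2,2-dimethyl-5-(3-methylbut-2-en-1-yl)-2H-chromen-6-yl]propylidene}benzenesulfonohydrazide | COc1cc(O)ccc1C(=NNS(=O)(=O)c1ccc(C)cc1)CCc1cc(OCOC)c2OC(C)(C)C=Cc2c1CC=C(C)C
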